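The strategy traces C5, the lactone carbinol and only stereocentre of the butenolide ring (O1, C2 to C5), back to a ketone, and opens the O1–C2 lactone bond. This gives a γ-keto acid whose ketone and carboxyl group sit cis on the C3=C4 double bond. Its ring tautomer is a racemic 5-hydroxybutenolide, made by singlet-oxygen oxidation of a 2,3,4-trisubstituted furan. The precursor carries the C3 methyl group, a C4 tert-butyl ester and a pentadec-14-enyl chain whose alkene masks the remote methyl ketone. In one operation a ketoreductase sets C5–H enantioselectively and acidification recloses the ring.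

Key step: step 5

Remark on numbering and descriptors: the text uses butenolide numbering (O1, C2 carbonyl, C3 methyl-bearing, C4 carboxyl-bearing, C5 carbinol). The systematic names use 2,5-dihydrofuran numbering, in which the carbinol carbon is C2. The target SMILES reads as (R) at this carbon. The open keto acid has the formal descriptor (E) because the tert-butoxycarbonyl group outranks the ketone, although ketone and carboxyl group are cis.

Assumption (chemistry): screening of an anti-Prelog, NADPH-dependent ketoreductase panel, if needed with one round of engineering on a hit, provides a variant that accepts the bulky open keto carboxylate.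

Step 1
Reactants: 1 11-bromoundecanoic acid; 2 5-bromopent-1-ene
Product: 5 hexadec-15-enoic acid, via pent-4-enylmagnesium bromide 3 (not isolated), via chloromagnesium 11-bromoundecanoate 4 (not isolated)
Conditions: 2, Mg, THF, reflux (gives 3); separately 1, MeMgCl (1.0 equiv), THF, −20 °C (gives 4); add 3 (1.3 equiv), Li2CuCl4 (3 mol %), THF, −20 °C to rt; 1 M HCl
Reagents that add atoms: none
Why: The Li2CuCl4-catalysed Kochi cross-coupling of a primary alkyl Grignard reagent with a primary alkyl bromide is fast at low temperature, the carboxyl group is shielded as its magnesium salt 4, and the C5 plus C11 union gives the C16 ω-alkenoic acid in one operation.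

Step 2
Reactants: 5 hexadec-15-enoic acid; 6 mono-tert-butyl malonate
Product: 8 tert-butyl 3-oxooctadec-17-enoate, via acyl imidazolide 7 (not isolated)
Conditions: 5, 1,1'-carbonyldiimidazole (1.1 equiv), THF, rt (gives 7); then 6 (1.5 equiv), MgCl2 (1.5 equiv), Et3N (3 equiv), MeCN/THF, rt to 40 °C; aq. citric acid
Reagents that add atoms: none
Why: In this Masamune–Brooks decarboxylative Claisen condensation the magnesium enolate of the malonate half-ester is C-acylated by 7 and loses CO2, under near-neutral conditions that leave the alkene and the tert-butyl ester untouched.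

Step 3
Reactants: 8 tert-butyl 3-oxooctadec-17-enoate; 9 chloroacetone
Product: 11 tert-butyl 4-methyl-2-(pentadec-14-en-1-yl)furan-3-carboxylate, via hydroxydihydrofuran 10 (not isolated)
Conditions: 9 (1.2 equiv), pyridine, 50 °C; then PPTS (10 mol %), toluene, 60 °C
Reagents that add atoms: none
Why: In this Feist–Benary furan synthesis the weak amine base lets the active methylene of 8 add to the ketone carbonyl of 9 (aldol), the enol oxygen displaces chloride in a 5-exo-tet closure to 10, and loss of water aromatises, so the methyl group ends at furan C4 and furan C5 keeps its hydrogen.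

Step 4
Reactants: 11 tert-butyl 4-methyl-2-(pentadec-14-en-1-yl)furan-3-carboxylate
Product: 13 tert-butyl 2-hydroxy-4-methyl-5-oxo-2-(pentadec-14-en-1-yl)-2,5-dihydrofuran-3-carboxylate (racemic hemiketal), via furan endoperoxide 12 (not isolated)
Conditions: O2 (1 atm), tetraphenylporphyrin (0.5 mol %), white LED, iPr2NEt (1.5 equiv), CH2Cl2, −78 °C, then warm to rt
Reagents that add atoms: dioxygen (as singlet oxygen), O=O
Why: The [4+2] cycloaddition of singlet oxygen across furan C2/C5 gives 12, whose only bridgehead hydrogen is removed by the hindered amine in a Kornblum–DeLaMare fragmentation, so only one regioisomeric hydroxybutenolide can form, while the monosubstituted chain alkene is far too unreactive for an ene reaction.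

Step 5
Reactants: 13 tert-butyl 2-hydroxy-4-methyl-5-oxo-2-(pentadec-14-en-1-yl)-2,5-dihydrofuran-3-carboxylate
Product: 16 tert-butyl (2R)-4-methyl-5-oxo-2-(pentadec-14-en-1-yl)-2,5-dihydrofuran-3-carboxylate, via open keto acid 14 (not isolated), via hydroxy acid 15 (not isolated)
Conditions: (R)-selective (anti-Prelog) ketoreductase variant chosen by screening, NADP+ (cat.), D-glucose (1.5 equiv), glucose dehydrogenase, KH2PO4/K2HPO4 buffer (0.2 M, pH 7.5), DMSO (10 % v/v), 30 °C; then aq. citric acid to pH 3, MTBE, rt
Reagents that add atoms: none
Why: At pH 7.5 hemiketal 13 opens to the achiral carboxylate of 14, in which the double bond inherited from the furan holds the C5 ketone and the C2 carboxylate on the same side. Enzyme-bound NADPH transfers hydride to the Si face of that ketone, and glucose with glucose dehydrogenase makes the reduction irreversible; the closest known chemistry is the ketoreductase reduction of γ-keto acids and esters with lactonisation, and of enones to allylic alcohols. On protonation the C5 hydroxyl of 15 attacks the C2 carboxyl carbon in a 5-exo-trig closure that forms O1–C2 and expels water. The (R) configuration at C5 is controlled only by the active site of the chosen variant, which has to distinguish a slim n-alkyl chain from a branched, fully substituted alkenyl group. The step also needs chemoselectivity against a second carbonyl group and against ester hydrolysis, which the substrate secures by carrying the chain terminus as an alkene that the enzyme cannot reduce and the C4 ester as a hindered tert-butyl ester. The amphiphilic carboxylate form together with DMSO should keep the lipophilic substrate accessible, and no base strong enough to remove the new γ-hydrogen is present.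

Step 6
Reactants: 16 tert-butyl (2R)-4-methyl-5-oxo-2-(pentadec-14-en-1-yl)-2,5-dihydrofuran-3-carboxylate
Product: 17 tert-butyl (2R)-4-methyl-5-oxo-2-(14-oxopentadecyl)-2,5-dihydrofuran-3-carboxylate
Conditions: PdCl2 (10 mol %), CuCl (30 mol %), O2 (1 atm), DMF/H2O (7:1), rt
Reagents that add atoms: water, O
Why: In this Tsuji–Wacker oxidation divalent palladium activates the unhindered terminal alkene for Markovnikov attack of water, β-hydride elimination and tautomerisation give the methyl ketone, CuCl/O2 reoxidises zerovalent palladium, and the tetrasubstituted electron-poor ring alkene, the tert-butyl ester and C5 are left alone in the weakly acidic medium.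

Step 7
Reactants: 17 tert-butyl (2R)-4-methyl-5-oxo-2-(14-oxopentadecyl)-2,5-dihydrofuran-3-carboxylate
Product: 18 isomuronic acid, (2R)-4-methyl-5-oxo-2-(14-oxopentadecyl)-2,5-dihydrofuran-3-carboxylic acid
Conditions: CF3CO2H/CH2Cl2 (1:4), 0 °C to rt
Reagents that add atoms: none
Why: Acidolysis of the tert-butyl ester through the tert-butyl cation (AAL1 pathway) releases isobutene and the free acid without any base, so the lactone stays closed and the acidic γ-hydrogen at C5 is not exchanged.

Compound list
1 | 11-bromoundecanoic acid | OC(=O)CCCCCCCCCCBr | starting material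
2 | 5-bromopent-1-ene | C=CCCCBr | starting material
3 | pent-4-enylmagnesium bromide | C=CCCC[Mg]Br | intermediate
4 | chloromagnesium 11-bromoundecanoate | [O-]C(=O)CCCCCCCCCCBr.[Mg+2].[Cl-] | intermediate
5 | hexadec-15-enoic acid | C=CCCCCCCCCCCCCCC(=O)O | intermediate
6 | mono-tert-butyl malonate (3-tert-butoxy-3-oxopropanoic acid) | OC(=O)CC(=O)OC(C)(C)C | starting material
7 | 1-(hexadec-15-enoyl)-1H-imidazole | C=CCCCCCCCCCCCCCC(=O)n1ccnc1 | intermediate
8 | tert-butyl 3-oxooctadec-17-enoate | C=CCCCCCCCCCCCCCC(=O)CC(=O)OC(C)(C)C | intermediate
9 | chloroacetone | CC(=O)CCl | starting material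
10 | tert-butyl 4-hydroxy-4-methyl-2-(pentadec-14-en-1-yl)-4,5-dihydrofuran-3-carboxylate (racemic) | C=CCCCCCCCCCCCCCC1=C(C(=O)OC(C)(C)C)C(C)(O)CO1 | intermediate
11 | tert-butyl 4-methyl-2-(pentadec-14-en-1-yl)furan-3-carboxylate | C=CCCCCCCCCCCCCCc1occ(C)c1C(=O)OC(C)(C)C | intermediate
12 | tert-butyl 5-methyl-1-(pentadec-14-en-1-yl)-2,3,7-trioxabicyclo[2.2.1]hept-5-ene-6-carboxylate (racemic) | C=CCCCCCCCCCCCCCC12OOC(O1)C(C)=C2C(=O)OC(C)(C)C | intermediate
13 | tert-butyl 2-hydroxy-4-methyl-5-oxo-2-(pentadec-14-en-1-yl)-2,5-dihydrofuran-3-carboxylate (racemic hemiketal) | C=CCCCCCCCCCCCCCC1(O)OC(=O)C(C)=C1C(=O)OC(C)(C)C | intermediate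
14 | (2E)-3-(tert-butoxycarbonyl)-2-methyl-4-oxononadeca-2,18-dienoic acid (ketone and carboxyl group cis; carboxylate at pH 7.5) | OC(=O)/C(C)=C(\C(=O)CCCCCCCCCCCCCC=C)C(=O)OC(C)(C)C | intermediate
15 | (2E,4R)-3-(tert-butoxycarbonyl)-4-hydroxy-2-methylnonadeca-2,18-dienoic acid | OC(=O)/C(C)=C(\[C@H](O)CCCCCCCCCCCCCC=C)C(=O)OC(C)(C)C | intermediate
16 | tert-butyl (2R)-4-methyl-5-oxo-2-(pentadec-14-en-1-yl)-2,5-dihydrofuran-3-carboxylate | C=CCCCCCCCCCCCCC[C@H]1OC(=O)C(C)=C1C(=O)OC(C)(C)C | intermediate
17 | tert-butyl (2R)-4-methyl-5-oxo-2-(14-oxopentadecyl)-2,5-dihydrofuran-3-carboxylate | CC(=O)CCCCCCCCCCCCC[C@H]1OC(=O)C(C)=C1C(=O)OC(C)(C)C | intermediate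
18 | isomuronic acid, (2R)-4-methyl-5-oxo-2-(14-oxopentadecyl)-2,5-dihydrofuran-3-carboxylic acid | CC(=O)CCCCCCCCCCCCC[C@H]1OC(=O)C(C)=C1C(=O)O | target

Total step count: 7. Longest linear sequence: 7 steps (from 1 or 2 to 18).

Steps most likely to fail

Risk 1, step 5. Turnover may be slow or absent, because the ketone is flanked by a fully substituted alkene and the substrate aggregates in water. Facial discrimination by the available variants may also be insufficient. The fallback sets out from 13. Alkylation of its carboxylate with MeI and K2CO3 in DMF traps the open tautomer as 1-tert-butyl 4-methyl (2E)-2-(hexadec-15-enoyl)-3-methylbut-2-enedioate F1. F1 then undergoes Corey–Bakshi–Shibata reduction with (S)-2-methyl-CBS-oxazaborolidine and catecholborane in toluene at −78 °C. This borane source does not hydroborate the terminal alkene at that temperature, and the branched alkenyl group acts as the large substituent. The reduction should give 1-tert-butyl 4-methyl (2E)-2-[(1R)-1-hydroxyhexadec-15-en-1-yl]-3-methylbut-2-enedioate F2. F2 lactonises onto the cis methyl ester, with catalytic PPTS if needed, and the route is rejoined at 16.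

Risk 2, step 3. Competing C-alkylation of the enolate at the chloromethyl carbon, followed by Paal–Knorr closure, would move the methyl group to furan C5. The sequence may also stall before dehydration, or the tert-butyl ester may be lost during the acid treatment. The fallback sets out from 8 and uses a regiospecific 3-methylfuran annulation. Propargyl bromide and dimethyl sulfide in MeCN give dimethyl(prop-2-yn-1-yl)sulfonium bromide F3, which is heated with 8 and t-BuOK in THF/t-BuOH. The salt isomerises to the allenyl sulfonium ion and the enolate carbon adds to its central carbon. The enol oxygen then displaces dimethyl sulfide, and the exocyclic alkene moves into the ring. The route is rejoined at 11.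

Risk 3, step 4. The cycloaddition may be sluggish because the ester deactivates the furan, or the endoperoxide may rearrange thermally before the amine acts. The fallback sets out from 11 and replaces the cycloaddition by an ionic oxidative ring opening. NBS (1.0 equiv) and NaHCO3 in acetone/H2O at −20 °C should give tert-butyl (2E)-2-(hexadec-15-enoyl)-3-methyl-4-oxobut-2-enoate F4. Pinnick oxidation of its aldehyde follows (NaClO2, NaH2PO4, 2-methylbut-2-ene, t-BuOH/H2O), with the scavenger protecting the chain alkene. This gives the open acid 14, which closes to the hemiketal, and the route is rejoined at 13.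

Further compounds
F1 | step 5 | 1-tert-butyl 4-methyl (2E)-2-(hexadec-15-enoyl)-3-methylbut-2-enedioate | COC(=O)/C(C)=C(\C(=O)CCCCCCCCCCCCCC=C)C(=O)OC(C)(C)C
F2 | step 5 | 1-tert-butyl 4-methyl (2E)-2-[(1R)-1-hydroxyhexadec-15-en-1-yl]-3-methylbut-2-enedioate | COC(=O)/C(C)=C(\[C@H](O)CCCCCCCCCCCCCC=C)C(=O)OC(C)(C)C
F3 | step 3 | dimethyl(prop-2-yn-1-yl)sulfonium bromide | C#CC[S+](C)C.[Br-]
F4 | step 4 | tert-butyl (2E)-2-(hexadec-15-enoyl)-3-methyl-4-oxobut-2-enoate | O=C/C(C)=C(\C(=O)CCCCCCCCCCCCCC=C)C(=O)OC(C)(C)C
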